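**Plan**

- Retrosynthesis: open a cyclic anhydride (masked diacid); cut the bond between the cyclohexane quaternary carbon Cc (CH3, bicycle) and the bicyclooctane CH (decarboxylative radical conjugate addition); cut ring A (the cyclohexane) at CH2–Ca (Ca = quaternary carbon with CH3 and CO2H) and at Cb–Cc (Cb = CH–CO2H) as an alkylation/Michael pair; cut the bicyclo[3.2.1]octenone at CH–C(=CH2) (enol silane onto alkyne) and then to a Diels–Alder pair.
- Enabling feature: Ca and Cb of ring A carry cis CO2H groups, i.e. a latent butenolide. Ca is then the α-carbon of a γ-lactone whose enolate forms only there, by conjugate addition at Cb, and is alkylated by the chain CH2Br; the temporary cis-fused lactone acetal closes ring A and fixes Ca.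
- Forward: chiral butenolide + bromo ester → ring A → redox-active ester with anhydride; separately amino-siloxy diene + propargyl acrolein → cyclohexenone → bicyclo[3.2.1]octenone; the two fragments are joined at Cc, then the anhydride is opened.
- Stereochemistry: menthyl acetal centre → Cb (anti addition) → Ca (cis fusion). Cc is carried as an epimer mixture and both epimers converge through one planar radical that bonds on the convex face; the same step sets the bicyclic CH on the exo face of the enone. The bicyclic quaternary carbon comes from a catalytic asymmetric Diels–Alder reaction; the bridgehead CH follows from bridging.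

Key step: step 4

Assumption: the 3-methyl menthyl acetal is taken to behave like its unsubstituted parent, the d-menthyl acetal crystallizing as the 5S epimer; if the series crystallizes the other way, l-menthol delivers the same 5S centre.
Assumption: for the chromium salen catalyst of step 9, the antipode that delivers the R-configured cyclohexenone is the one to be used.

**Step 1**
Reactants: 1 3-methylfuran-2-carboxylic acid
Product: 3 5-hydroxy-3-methylfuran-2(5H)-one (racemic), via endoperoxide 2 (not isolated)
Conditions: O2, hν (visible), rose bengal disodium salt C20H2Cl4I4Na2O5 (cat.), MeOH, 0 °C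
Reagents that add atoms: dioxygen, O=O
Why: [4+2] addition of singlet oxygen across C2/C5 of the furan and decarboxylative fragmentation of the endoperoxide (photooxygenation of 2-furoic acids) should leave the former C2 as the lactone carbonyl, so that the methyl group sits α to it.

**Step 2**
Reactants: 3 5-hydroxy-3-methylfuran-2(5H)-one; 4 (+)-menthol
Product: 5 (5S)-3-methyl-5-{[(1S,2R,5S)-5-methyl-2-(propan-2-yl)cyclohexyl]oxy}furan-2(5H)-one
Conditions: TsOH·H2O (cat.), toluene, reflux (Dean–Stark); crystallization from hexane, mother liquor re-equilibrated with acid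
Reagents that add atoms: none
Why: acid-catalysed acetalization of the pseudo-acid gives two acetal epimers that interconvert under acid, so crystallization should funnel the material into the 5S epimer (crystallization-induced diastereomer transformation, as in the parent menthyloxyfuranone series).

**Step 3**
Reactants: 6 benzyl propanoate; 7 1,3-dibromopropane
Product: 9 benzyl 5-bromo-2-methylpentanoate (racemic), via lithium enolate 8 (not isolated)
Conditions: LiN(i-Pr)2, THF, −78 °C; then 7 (4 equiv), DMPU, −78 → −30 °C
Reagents that add atoms: none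
Why: ester enolate alkylation with an excess of the dihalide should give the monoalkylated bromo ester, whose stereocentre is of no consequence.

**Step 4**
Reactants: 9 benzyl 5-bromo-2-methylpentanoate; 5 the (5S)-menthyloxy butenolide
Product: 12 benzyl (3S,3aS,7aR)-4,7a-dimethyl-3-(d-menthyloxy)-1-oxooctahydro-2-benzofuran-4-carboxylate as both C4 epimers, via lithium enolate 10 (not isolated), via lactone enolate 11 (not isolated)
Conditions: LiN(i-Pr)2, THF, −78 °C; add 5, −78 °C; then DMPU, −78 → 0 °C
Reagents that add atoms: none
Why: Enolate 10 adds in conjugate fashion to the butenolide β-carbon (future Cb) on the face anti to the menthyloxy group, which creates lactone enolate 11 regiospecifically at the methyl-bearing α-carbon (future Ca), and this enolate displaces the primary bromide to form the CH2–Ca bond. The closest known reaction type is the tandem conjugate addition/enolate alkylation of 5-alkoxyfuran-2(5H)-ones (Michael-initiated ring closure), here with the alkylation made intramolecular. Ring A closes in the 6-exo-tet mode with the enolate C=C exocyclic to the new ring. Cb is controlled by the acetal stereocentre (anti addition) and Ca by the ring fusion, because a six-membered ring can only close cis onto the γ-lactone, so CH3 and H at the fusion end up on the same face whatever the configuration of the acyclic quaternary carbon Cc. The step needs conjugate addition to outrun proton transfer from the acetal CH and four-membered ring closure of 10, and C- over O-alkylation; low temperature, the absence of any other acidic C–H in 11 (Cb is flanked by the acetal carbon, the ester α-carbon is quaternary) and the short tether should secure this. Both Cc epimers of 12 are expected and both are used, since this centre is erased and reset in step 12.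

**Step 5**
Reactants: 12 the benzyl ester lactone acetal
Product: 13 (3S,3aS,7aR)-4,7a-dimethyl-3-(d-menthyloxy)-1-oxooctahydro-2-benzofuran-4-carboxylic acid as both C4 epimers
Conditions: H2 (1 atm), Pd/C, EtOAc, rt
Reagents that add atoms: none
Why: hydrogenolysis of the benzyl ester should free the hindered tertiary acid while the lactone acetal, which has no benzylic C–O bond, stays intact.

**Step 6**
Reactants: 13 the carboxylic acid
Product: 14 1,3-dioxoisoindolin-2-yl ester of 13 (N-acyloxyphthalimide; ring stereocentres as in 13)
Conditions: N-hydroxyphthalimide, N,N'-diisopropylcarbodiimide, 4-(dimethylamino)pyridine (cat.), CH2Cl2, rt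
Reagents that add atoms: N-hydroxyphthalimide, ON1C(=O)c2ccccc2C1=O
Why: carbodiimide esterification (Steglich type) converts the acid into a redox-active ester before the latent anhydride is unveiled, so that no free carboxyl can exchange with it.

**Step 7**
Reactants: 14 the redox-active ester
Product: 16 1,3-dioxoisoindolin-2-yl 4,7a-dimethyl-1,3-dioxooctahydro-2-benzofuran-4-carboxylate (cis-fused anhydride; fusion CH3 and H cis; both C4 epimers), via lactol 15 (not isolated)
Conditions: CF3CO2H/H2O (4:1), 50 °C; then Dess–Martin periodinane, CH2Cl2, rt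
Reagents that add atoms: water, O
Why: aqueous acid should hydrolyse the acylal to the lactol and release the auxiliary, and Dess–Martin oxidation of the hemiacetal OH then gives the cis-fused anhydride, which protects both future carboxyl groups without changing the ring-fusion centres.

**Step 8**
Reactants: 17 pent-4-ynal
Product: 18 2-methylidenepent-4-ynal
Conditions: 37% aq. CH2O, pyrrolidine (10 mol %), propionic acid (10 mol %), i-PrOH, 45 °C
Reagents that add atoms: formaldehyde, C=O
Why: amine-catalysed α-methylenation of an aldehyde (Mannich condensation and elimination) installs the 2-substituted acrolein.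

**Step 9**
Reactants: 18 2-methylidenepent-4-ynal; 19 (E)-3-[(tert-butyldimethylsilyl)oxy]-N,N-dimethylbuta-1,3-dien-1-amine
Product: 21 (R)-4-oxo-1-(prop-2-yn-1-yl)cyclohex-2-ene-1-carbaldehyde, via cycloadduct 20 (not isolated)
Conditions: [Cr(salen)]SbF6 (5 mol %; ligand antipode chosen to give (R)-21; salen = trans-N,N'-bis(3,5-di-tert-butylsalicylidene)cyclohexane-1,2-diaminate; trivalent chromium), 4 Å MS, CH2Cl2, −40 °C; then 1 M HCl, THF, 0 °C
Reagents that add atoms: none
Why: catalytic asymmetric Diels–Alder reaction of a 1-amino-3-siloxydiene with a 2-substituted acrolein, in which the diene CH2 bonds to the acrolein CH2 and the amino carbon to the substituted carbon while the chiral Lewis acid selects the enal face and so sets the quaternary centre; acid then hydrolyses the enol silane and eliminates dimethylamine to the enone.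

**Step 10**
Reactants: 21 the cyclohexenone aldehyde
Product: 22 (R)-4-[(tert-butyldimethylsilyl)oxy]-1-(prop-2-yn-1-yl)cyclohexa-2,4-diene-1-carbaldehyde
Conditions: t-BuMe2SiOTf, Et3N, CH2Cl2, −78 → 0 °C
Reagents that add atoms: tert-butyldimethylsilyl trifluoromethanesulfonate, CC(C)(C)[Si](C)(C)OS(=O)(=O)C(F)(F)F
Why: soft enolization of the enone can only take place at the α' CH2 because the γ carbon is quaternary, so the cross-conjugated silyloxydiene should form as a single regioisomer.

**Step 11**
Reactants: 22 the silyloxydiene
Product: 23 (1R,5R)-6-methylidene-4-oxobicyclo[3.2.1]oct-2-ene-1-carbaldehyde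
Conditions: Ph3PAuNTf2 (5 mol %), CH2Cl2/MeOH (10:1), rt
Reagents that add atoms: none
Why: gold-catalysed carbocyclization of a silyl enol ether onto a terminal alkyne (Conia-ene type, 5-exo-dig) should give the exocyclic methylene after protodeauration, and the two-carbon bridge can only form on the face that carries the propargyl group, which sets the bridgehead CH.

**Step 12**
Reactants: 16 the redox-active ester anhydride; 23 the bicyclic enone
Product: 24 cyclic anhydride of the target diacid (cis-fused; all stereocentres as in 25)
Conditions: Ru(bpy)3(PF6)2 (1 mol %), diethyl 2,6-dimethyl-1,4-dihydropyridine-3,5-dicarboxylate (1.5 equiv), CH2Cl2, blue LEDs, rt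
Reagents that add atoms: none
Why: photoredox decarboxylative radical conjugate addition (Giese type) in which both Cc epimers of 16 give one planar tertiary radical that should bond on the convex face of the cis-fused bicycle (the face of the fusion H and CH3) to the exo face of the enone β-carbon (axial attack, anti to the two-carbon bridge), setting Cc and the bicyclic CH together.

**Step 13**
Reactants: 24 the anhydride
Product: 25 (1R,2S,3S)-3-[(1R,2S,5R)-1-formyl-6-methylidene-4-oxobicyclo[3.2.1]octan-2-yl]-1,3-dimethylcyclohexane-1,2-dicarboxylic acid (CNP0320711.1)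
Conditions: LiOH·H2O (3 equiv), THF/H2O, 0 °C → rt; then 1 M HCl to pH 2, 0 °C
Reagents that add atoms: water, O
Why: mild basic hydrolysis of the cyclic anhydride and acidification should release the cis diacid, the non-enolizable aldehyde, the ketone and the exocyclic alkene being inert under these conditions.

**Compound list**

1 | 3-methylfuran-2-carboxylic acid | Cc1ccoc1C(=O)O | starting material
2 | 6-methyl-2,3,7-trioxabicyclo[2.2.1]hept-5-ene-1-carboxylic acid (endoperoxide, racemic) | CC1=CC2OOC1(C(=O)O)O2 | intermediate
3 | 5-hydroxy-3-methylfuran-2(5H)-one (racemic) | CC1=CC(O)OC1=O | intermediate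
4 | (+)-menthol, (1S,2R,5S)-5-methyl-2-(propan-2-yl)cyclohexan-1-ol | O[C@@H]1[C@@H](C(C)C)CC[C@H](C)C1 | starting material
5 | (5S)-3-methyl-5-{[(1S,2R,5S)-5-methyl-2-(propan-2-yl)cyclohexyl]oxy}furan-2(5H)-one | CC1=C[C@@H](O[C@@H]2[C@@H](C(C)C)CC[C@H](C)C2)OC1=O | intermediate
6 | benzyl propanoate | CCC(=O)OCc1ccccc1 | starting material
7 | 1,3-dibromopropane | BrCCCBr | starting material
8 | lithium enolate of 6 | [Li]OC(=CC)OCc1ccccc1 | intermediate
9 | benzyl 5-bromo-2-methylpentanoate (racemic) | CC(CCCBr)C(=O)OCc1ccccc1 | intermediate
10 | lithium enolate of 9 | [Li]OC(=C(C)CCCBr)OCc1ccccc1 | intermediate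
11 | lithium lactone enolate of the conjugate adduct of 10 and 5 (acyclic quaternary carbon as both epimers) | [Li]OC1=C(C)[C@H](C(C)(CCCBr)C(=O)OCc2ccccc2)[C@@H](O[C@@H]3[C@@H](C(C)C)CC[C@H](C)C3)O1 | intermediate
12 | benzyl (3S,3aS,7aR)-4,7a-dimethyl-3-(d-menthyloxy)-1-oxooctahydro-2-benzofuran-4-carboxylate (cis-fused; menthyloxy anti to ring A; both C4 epimers) | O=C(OCc1ccccc1)C2(C)CCC[C@]3(C)[C@H]2[C@@H](O[C@@H]4[C@@H](C(C)C)CC[C@H](C)C4)OC3=O | intermediate
13 | (3S,3aS,7aR)-4,7a-dimethyl-3-(d-menthyloxy)-1-oxooctahydro-2-benzofuran-4-carboxylic acid (both C4 epimers) | OC(=O)C1(C)CCC[C@]2(C)[C@H]1[C@@H](O[C@@H]3[C@@H](C(C)C)CC[C@H](C)C3)OC2=O | intermediate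
14 | 1,3-dioxoisoindolin-2-yl ester of 13 (ring stereocentres as in 13) | O=C(ON1C(=O)c2ccccc2C1=O)C3(C)CCC[C@]4(C)[C@H]3[C@@H](O[C@@H]5[C@@H](C(C)C)CC[C@H](C)C5)OC4=O | intermediate
15 | lactol from 14 (3-hydroxy lactone; anomers) | O=C(ON1C(=O)c2ccccc2C1=O)C3(C)CCC[C@]4(C)[C@H]3C(O)OC4=O | intermediate
16 | 1,3-dioxoisoindolin-2-yl 4,7a-dimethyl-1,3-dioxooctahydro-2-benzofuran-4-carboxylate (cis-fused anhydride; fusion CH3 and H cis; both C4 epimers) | O=C(ON1C(=O)c2ccccc2C1=O)C3(C)CCC[C@]4(C)[C@H]3C(=O)OC4=O | intermediate
17 | pent-4-ynal | C#CCCC=O | starting material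
18 | 2-methylidenepent-4-ynal | C#CCC(=C)C=O | intermediate
19 | (E)-3-[(tert-butyldimethylsilyl)oxy]-N,N-dimethylbuta-1,3-dien-1-amine | CN(C)/C=C/C(=C)O[Si](C)(C)C(C)(C)C | starting material
20 | (1R,2R)-4-[(tert-butyldimethylsilyl)oxy]-2-(dimethylamino)-1-(prop-2-yn-1-yl)cyclohex-3-ene-1-carbaldehyde (amino cis to formyl) | C#CC[C@]1(C=O)CCC(O[Si](C)(C)C(C)(C)C)=C[C@H]1N(C)C | intermediate
21 | (R)-4-oxo-1-(prop-2-yn-1-yl)cyclohex-2-ene-1-carbaldehyde | C#CC[C@]1(C=O)CCC(=O)C=C1 | intermediate
22 | (R)-4-[(tert-butyldimethylsilyl)oxy]-1-(prop-2-yn-1-yl)cyclohexa-2,4-diene-1-carbaldehyde | C#CC[C@]1(C=O)CC=C(O[Si](C)(C)C(C)(C)C)C=C1 | intermediate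
23 | (1R,5R)-6-methylidene-4-oxobicyclo[3.2.1]oct-2-ene-1-carbaldehyde | C=C1C[C@]2(C=O)C[C@H]1C(=O)C=C2 | intermediate
24 | cyclic anhydride of 25 | C=C1C[C@]2(C=O)C[C@H]1C(=O)C[C@H]2[C@]1(C)CCC[C@]3(C)[C@H]1C(=O)OC3=O | intermediate
25 | (1R,2S,3S)-3-[(1R,2S,5R)-1-formyl-6-methylidene-4-oxobicyclo[3.2.1]octan-2-yl]-1,3-dimethylcyclohexane-1,2-dicarboxylic acid | C=C1C[C@]2(C=O)C[C@H]1C(=O)C[C@H]2[C@]1(C)CCC[C@@](C)(C(=O)O)[C@H]1C(=O)O | target

**Summary**

Total step count: 13. Longest linear sequence: 8 steps (steps 1, 2, 4, 5, 6, 7, 12, 13).

**Steps most likely to fail**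

Step 12. The tertiary radical may be reduced before it adds to the enone β-carbon, which lies next to the quaternary bridgehead, or it may add with insufficient exo-face selectivity. The fallback sets out from 16 and 18 and comes back at 24; it forms the ring of the bicycle after the quaternary centre has been made. The radical from 16 is added under the same photoredox conditions to but-3-yn-2-one (CC(=O)C#C), which after iodine-catalysed equilibration should give the (E)-enone F1. i-Pr3SiOTf/Et3N converts F1 into the 2-silyloxydiene F2. A Lewis acid-promoted (Me2AlCl, CH2Cl2, −78 °C) endo Diels–Alder reaction of F2 with 18 is expected to give the cyclohexene F3 with the formyl group cis to the ring A carbon; the diene should be attacked anti to the ring-fusion CH of ring A. Dilute HCl liberates the ketone F4, t-BuMe2SiOTf/Et3N should enolize the CH2 remote from the quaternary substituent to give F5, and Ph3PAuNTf2 in CH2Cl2/MeOH closes the five-membered ring to 24.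

Step 4. Proton transfer from the acetal CH of 5 to the hindered enolate 10 would erase the acetal configuration; conjugate addition to the α-methyl butenolide may also be slow enough for four-membered ring closure of 10 to intervene. The fallback sets out from 9 and comes back at 12. Enolate 10 is added to the commercial, more electrophilic (5S)-5-(d-menthyloxy)furan-2(5H)-one F6, and the same tandem addition/alkylation should give the cis-fused lactone F7, which lacks the ring-fusion methyl. Deprotonation of its only acidic CH (LiN(i-Pr)2, THF, −78 °C) and methylation with iodomethane on the convex face, cis fusion again being the only accessible mode, should give 12.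

Step 7. The redox-active ester may be hydrolysed, or the acylal may be cleaved incompletely, under aqueous acid. The fallback sets out from 14 and 23 and comes back at 24; it moves the unmasking behind the fragment union. 14 is coupled with 23 under the conditions of step 12 to give F8 with the menthyl acetal retained. Brief treatment with CF3CO2H/H2O at 0 °C → rt should give the lactol F9, and Dess–Martin periodinane, to which the aldehyde is inert, oxidizes the hemiacetal to 24.

**Further compounds**

F1 | step 12 | cis-fused anhydride of ring A bearing an (E)-3-oxobut-1-en-1-yl group on Cc | CC(=O)/C=C/[C@]1(C)CCC[C@]2(C)[C@H]1C(=O)OC2=O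
F2 | step 12 | 2-(triisopropylsilyloxy)diene from F1 | C=C(O[Si](C(C)C)(C(C)C)C(C)C)/C=C/[C@]1(C)CCC[C@]2(C)[C@H]1C(=O)OC2=O
F3 | step 12 | endo Diels–Alder adduct of F2 and 18 (formyl cis to the ring A carbon) | C#CC[C@]1(C=O)CCC(O[Si](C(C)C)(C(C)C)C(C)C)=C[C@H]1[C@]2(C)CCC[C@]3(C)[C@H]2C(=O)OC3=O
F4 | step 12 | cyclohexanone from F3 | C#CC[C@]1(C=O)CCC(=O)C[C@H]1[C@]2(C)CCC[C@]3(C)[C@H]2C(=O)OC3=O
F5 | step 12 | tert-butyldimethylsilyl enol ether of F4 with the double bond remote from ring A | C#CC[C@]1(C=O)CC=C(O[Si](C)(C)C(C)(C)C)C[C@H]1[C@]2(C)CCC[C@]3(C)[C@H]2C(=O)OC3=O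
F6 | step 4 | (5S)-5-{[(1S,2R,5S)-5-methyl-2-(propan-2-yl)cyclohexyl]oxy}furan-2(5H)-one (commercial) | O=C1C=C[C@@H](O[C@@H]2[C@@H](C(C)C)CC[C@H](C)C2)O1
F7 | step 4 | analogue of 12 with H in place of the ring-fusion methyl (cis-fused; both C4 epimers) | O=C(OCc1ccccc1)C2(C)CCC[C@@H]3[C@H]2[C@@H](O[C@@H]4[C@@H](C(C)C)CC[C@H](C)C4)OC3=O
F8 | step 7 | coupling product of 14 and 23 with the menthyl acetal retained | C=C1C[C@]2(C=O)C[C@H]1C(=O)C[C@H]2[C@]3(C)CCC[C@]4(C)[C@H]3[C@@H](O[C@@H]5[C@@H](C(C)C)CC[C@H](C)C5)OC4=O
F9 | step 7 | lactol from F8 | C=C1C[C@]2(C=O)C[C@H]1C(=O)C[C@H]2[C@]3(C)CCC[C@]4(C)[C@H]3C(O)OC4=O
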